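Ring B is closed last across C5–C6 and C8–C9 (drimane numbering), a formal [3+3] union of a ring A keto aldehyde with a four-carbon 4-oxybut-2-enal unit. The key step is a one-flask Claisen rearrangement and intramolecular vinylogous aldol addition: its precursor is the allyl vinyl ether C9=C11–O–C6–C7=C8–C12HO hanging on C10 next to the C5 ketone; the sigmatropic shift forges C8–C9, then the C12 dienolate adds through C6 to C5. This exploits the hidden vinylogous aldol C5(OH)–C6–C7=C8–C12HO of ring B and the 1,4-dialdehyde C11/C12. Ring A comes from 2,6,6-trimethylcyclohexenone: C1 is set by copper catalysis; C10, C9 and C5 are relayed from it.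

Key step: step 9

Remarks and assumptions
- Numbering: C1 carries the ester, C4 the gem-dimethyl group, C5 the tertiary OH, C6 is the ring CH2, C7=C8 the ring alkene, C9 the CH bearing formyl carbon C11, C10 the angular-methyl carbon, C12 the formyl carbon on C8. TIPS = triisopropylsilyl.
- Compounds 1, 6 and 13 are taken as catalogue compounds.
- The sense of induction in step 1 is not derived here; the antipode of the bisphosphine that gives (3R)-3 is the one used.

Step 1
Reactants: 1 2,6,6-trimethylcyclohex-2-en-1-one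
Product: 3 (3R)-3-hydroxy-2,6,6-trimethylcyclohexan-1-one (both C2 epimers), via β-boryl ketone 2 (not isolated)
Conditions: CuCl (5 mol %), NaOC(CH3)3 (10 mol %), QuinoxP* (6 mol %; the antipode that gives (3R)-3), bis(pinacolato)diboron (1.1 equiv), MeOH (2 equiv), THF, 0 °C → rt; then NaBO3·4H2O, THF/H2O, rt
Reagents that add atoms: sodium perborate, NaBO3·4H2O, written as Na[B(OH)3(OOH)], [Na+].OO[B-](O)(O)O
Why: Copper-catalysed enantioselective conjugate borylation of the enone followed by stereoretentive oxidation of the C–B bond should set the carbinol centre (future C1) under catalyst control, while the C2 epimer mixture is irrelevant because C2 is enolised in step 2.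

Step 2
Reactants: 3 (3R)-3-hydroxy-2,6,6-trimethylcyclohexan-1-one
Product: 5 (2S,3R)-3-hydroxy-2,6,6-trimethyl-2-(prop-2-en-1-yl)cyclohexan-1-one (OH cis to the C2 methyl), via dilithium alkoxide enolate 4 (not isolated)
Conditions: LiN(CH(CH3)2)2 (2.3 equiv), THF, −78 → −10 °C; allyl bromide (1.5 equiv), DMPU, −78 → 0 °C; H2O
Reagents that add atoms: allyl bromide, C=CCBr
Why: This is the alkylation of an aldolate dianion (Fráter–Seebach type): the ketone can enolise only towards C2 because C6 is quaternary, the alkoxide is not a leaving group, and allyl bromide should enter anti to the adjacent lithium alkoxide, which sets the quaternary centre (future C10) with methyl cis to oxygen.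

Step 3
Reactants: 6 (E)-4-hydroxycinnamic acid (p-coumaric acid)
Product: 8 (E)-4-(triisopropylsilyloxy)cinnamic acid, via bis-silylated ester 7 (not isolated)
Conditions: TIPSCl (2.2 equiv), imidazole (4.5 equiv), DMF, rt; then AcOH/THF/H2O, rt
Reagents that add atoms: chlorotri(propan-2-yl)silane, CC(C)[Si](Cl)(C(C)C)C(C)C
Why: Silylation of phenol and acid followed by selective hydrolysis of the far more labile silyl ester should give the protected acid without touching the E alkene; no stereocentre is formed.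

Step 4
Reactants: 5 (2S,3R)-3-hydroxy-2,6,6-trimethyl-2-(prop-2-en-1-yl)cyclohexan-1-one, 8 (E)-4-(triisopropylsilyloxy)cinnamic acid
Product: 10 (1R,2S)-2,4,4-trimethyl-3-oxo-2-(prop-2-en-1-yl)cyclohexyl (E)-4-(triisopropylsilyloxy)cinnamate, via mixed anhydride 9 (not isolated)
Conditions: 8, 2,4,6-trichlorobenzoyl chloride (1.3 equiv), Et3N (3 equiv), THF, rt; then 5, DMAP (0.5 equiv), toluene, 40 °C
Reagents that add atoms: none
Why: Yamaguchi esterification: the mixed anhydride should acylate the hindered but equatorial secondary alcohol under DMAP catalysis with retention at the carbinol carbon.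

Step 5
Reactants: 10 (1R,2S)-2,4,4-trimethyl-3-oxo-2-(prop-2-en-1-yl)cyclohexyl (E)-4-(triisopropylsilyloxy)cinnamate
Product: 12 (1R,2S)-2,4,4-trimethyl-3-oxo-2-(2-oxoethyl)cyclohexyl (E)-4-(triisopropylsilyloxy)cinnamate, via diol 11 (not isolated)
Conditions: K2OsO4·2H2O (2 mol %), NaIO4 (4 equiv), 2,6-lutidine (2 equiv), 1,4-dioxane/H2O (3:1), rt
Reagents that add atoms: sodium periodate, [Na+].[O-][I](=O)(=O)=O (terminal oxidant and oxygen source through the osmate); water, O
Why: Lemieux–Johnson cleavage (dihydroxylation, then periodate glycol cleavage) should be selective because the electron-rich monosubstituted alkene reacts faster with the osmium reagent than the conjugated cinnamate alkene.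

Step 6
Reactants: 12 (1R,2S)-2,4,4-trimethyl-3-oxo-2-(2-oxoethyl)cyclohexyl (E)-4-(triisopropylsilyloxy)cinnamate, 13 (Z)-but-2-ene-1,4-diol
Product: 14 (1R,2S)-2-(4,7-dihydro-1,3-dioxepin-2-ylmethyl)-2,4,4-trimethyl-3-oxocyclohexyl (E)-4-(triisopropylsilyloxy)cinnamate
Conditions: 13 (3 equiv), PPTS (10 mol %), benzene, reflux, Dean–Stark
Reagents that add atoms: none
Why: Acid-catalysed acetalisation with removal of water should engage only the unhindered aldehyde, since the ketone between two quaternary carbons does not ketalise, and the seven-membered dioxepin is the normal acetal of this cis diol.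

Step 7
Reactants: 14 (1R,2S)-2-(4,7-dihydro-1,3-dioxepin-2-ylmethyl)-2,4,4-trimethyl-3-oxocyclohexyl (E)-4-(triisopropylsilyloxy)cinnamate
Product: 16 (1R,2S)-2-[(E)-2-{[(Z)-4-hydroxybut-2-en-1-yl]oxy}ethenyl]-2,4,4-trimethyl-3-oxocyclohexyl (E)-4-(triisopropylsilyloxy)cinnamate, via trimethylsilyl ether 15 (not isolated)
Conditions: TMSOTf (1.5 equiv), i-Pr2NEt (2.5 equiv), CH2Cl2, −20 → 0 °C; then K2CO3 (0.2 equiv), MeOH, 0 °C; filtration through basic alumina, used at once
Reagents that add atoms: none
Why: Gassman-type ring-opening elimination of the acetal: the silyl triflate ionises one C–O bond, Hünig's base removes a C9 proton of the oxocarbenium ion to give the enol ether (E favoured next to the quaternary carbon), and methanolysis frees the primary allylic alcohol.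

Step 8
Reactants: 16 (1R,2S)-2-[(E)-2-{[(Z)-4-hydroxybut-2-en-1-yl]oxy}ethenyl]-2,4,4-trimethyl-3-oxocyclohexyl (E)-4-(triisopropylsilyloxy)cinnamate
Product: 18 (1R,2S)-2,4,4-trimethyl-3-oxo-2-[(E)-2-{[(E)-4-oxobut-2-en-1-yl]oxy}ethenyl]cyclohexyl (E)-4-(triisopropylsilyloxy)cinnamate, via Z-enal 17 (not isolated)
Conditions: MnO2 (activated, 15 equiv), CH2Cl2, rt; filter; DABCO (10 mol %), CH2Cl2, rt
Reagents that add atoms: none
Why: Allylic oxidation with MnO2 should leave enol ether, cinnamate and silyl ether untouched, and amine-catalysed reversible conjugate addition should then equilibrate the Z enal to the more stable E enal.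

Step 9
Reactants: 18 (1R,2S)-2,4,4-trimethyl-3-oxo-2-[(E)-2-{[(E)-4-oxobut-2-en-1-yl]oxy}ethenyl]cyclohexyl (E)-4-(triisopropylsilyloxy)cinnamate
Product: 20 1β-[(E)-4-(triisopropylsilyloxy)cinnamoyloxy]-5α-hydroxydrim-7-ene-11,12-dial (9β-formyl, 9α-H), via Claisen dialdehyde 19 (not isolated)
Conditions: xylene (0.01 M, BHT), 150 °C, sealed tube; cool; DBU (0.2 equiv), −20 → 0 °C; AcOH, −20 °C
Reagents that add atoms: none
Why: Heating 18 should trigger a chair-like [3,3]-sigmatropic (Claisen) rearrangement of the allyl vinyl ether that forms C8–C9 and unveils the C11 aldehyde as 19; DBU then removes the doubly activated C8–H of this 2-vinyl-1,4-dialdehyde, and the C12 dienolate adds through its γ-carbon C6 to the C5 ketone, forming C5–C6 and the conjugated C7=C8 enal. The closest known reaction types are the aliphatic Claisen rearrangement and the intramolecular vinylogous aldol addition, run here as a one-flask cascade. Ring B closes by 6-exo-trig attack on the ketone with the nucleophilic C6=C7 unit inside the forming ring, the only feasible mode, since α-attack would give a four-membered ring and γ-attack on C11 a strained five-membered ring holding three contiguous sp2 carbons. C9 is set in the Claisen event by substrate control: the enol ether sits equatorial on C10 with its C=C eclipsing the axial C10 methyl, and the allyl terminus should add to the face flanked by the flat C5 carbonyl, not to the face shielded by the C1 acyloxy group, which places the formyl group cis to the C10 methyl. C5 is relayed from C9 and C10: with C9–H in the crowded position between C1 and C5, C8 lies anti to C1, so C6 reaches C5 along the equatorial trajectory of a chair-like transition state and the trans-decalin with axial 5-OH anti to the C10 methyl should result, whereas the cis-fused closure needs C8 folded under ring A. The step needs γ-regioselectivity, chemoselectivity for the ketone over the C11 aldehyde and kinetic control at C9 and C5; the first two are secured by ring size, the last by the higher acidity of C8–H than C9–H, the catalytic amount of base at low temperature and the acetic acid quench.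

Step 10
Reactants: 20 1β-[(E)-4-(triisopropylsilyloxy)cinnamoyloxy]-5α-hydroxydrim-7-ene-11,12-dial
Product: 21 1β-[(E)-4-hydroxycinnamoyloxy]-5α-hydroxydrim-7-ene-11,12-dial (CNP0323926.1)
Conditions: HF·pyridine, pyridine, THF, 0 °C → rt
Reagents that add atoms: none
Why: Fluoride-mediated cleavage of the aryl silyl ether under buffered, weakly acidic conditions should not epimerise C9, dehydrate the tertiary alcohol or touch the ester.

Compound list
1 | 2,6,6-trimethylcyclohex-2-en-1-one | CC1=CCCC(C)(C)C1=O | starting material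
2 | (3R)-2,6,6-trimethyl-3-(4,4,5,5-tetramethyl-1,3,2-dioxaborolan-2-yl)cyclohexan-1-one (C2 epimers) | CC1(C)CC[C@@H](B2OC(C)(C)C(C)(C)O2)C(C)C1=O | intermediate (not isolated)
3 | (3R)-3-hydroxy-2,6,6-trimethylcyclohexan-1-one (C2 epimers) | CC1(C)CC[C@@H](O)C(C)C1=O | intermediate
4 | dilithium alkoxide enolate of 3 | CC1(C)CC[C@@H](O[Li])C(C)=C1O[Li] | intermediate (not isolated)
5 | (2S,3R)-3-hydroxy-2,6,6-trimethyl-2-(prop-2-en-1-yl)cyclohexan-1-one | CC1(C)CC[C@@H](O)[C@](C)(CC=C)C1=O | intermediate
6 | (E)-4-hydroxycinnamic acid (p-coumaric acid) | O=C(O)/C=C/c1ccc(O)cc1 | starting material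
7 | triisopropylsilyl (E)-4-(triisopropylsilyloxy)cinnamate | CC(C)[Si](OC(=O)/C=C/c1ccc(O[Si](C(C)C)(C(C)C)C(C)C)cc1)(C(C)C)C(C)C | intermediate (not isolated)
8 | (E)-4-(triisopropylsilyloxy)cinnamic acid | O=C(O)/C=C/c1ccc(O[Si](C(C)C)(C(C)C)C(C)C)cc1 | intermediate
9 | (E)-4-(triisopropylsilyloxy)cinnamic 2,4,6-trichlorobenzoic anhydride | O=C(OC(=O)c1c(Cl)cc(Cl)cc1Cl)/C=C/c1ccc(O[Si](C(C)C)(C(C)C)C(C)C)cc1 | intermediate (not isolated)
10 | (1R,2S)-2,4,4-trimethyl-3-oxo-2-(prop-2-en-1-yl)cyclohexyl (E)-4-(triisopropylsilyloxy)cinnamate | CC1(C)CC[C@@H](OC(=O)/C=C/c2ccc(O[Si](C(C)C)(C(C)C)C(C)C)cc2)[C@](C)(CC=C)C1=O | intermediate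
11 | (1R,2S)-2-(2,3-dihydroxypropyl)-2,4,4-trimethyl-3-oxocyclohexyl (E)-4-(triisopropylsilyloxy)cinnamate (diol epimers) | CC1(C)CC[C@@H](OC(=O)/C=C/c2ccc(O[Si](C(C)C)(C(C)C)C(C)C)cc2)[C@](C)(CC(O)CO)C1=O | intermediate (not isolated)
12 | (1R,2S)-2,4,4-trimethyl-3-oxo-2-(2-oxoethyl)cyclohexyl (E)-4-(triisopropylsilyloxy)cinnamate | CC1(C)CC[C@@H](OC(=O)/C=C/c2ccc(O[Si](C(C)C)(C(C)C)C(C)C)cc2)[C@](C)(CC=O)C1=O | intermediate
13 | (Z)-but-2-ene-1,4-diol | OC/C=C\CO | starting material
14 | (1R,2S)-2-(4,7-dihydro-1,3-dioxepin-2-ylmethyl)-2,4,4-trimethyl-3-oxocyclohexyl (E)-4-(triisopropylsilyloxy)cinnamate | CC1(C)CC[C@@H](OC(=O)/C=C/c2ccc(O[Si](C(C)C)(C(C)C)C(C)C)cc2)[C@](C)(CC2OCC=CCO2)C1=O | intermediate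
15 | (1R,2S)-2,4,4-trimethyl-3-oxo-2-[(E)-2-{[(Z)-4-(trimethylsilyloxy)but-2-en-1-yl]oxy}ethenyl]cyclohexyl (E)-4-(triisopropylsilyloxy)cinnamate | CC1(C)CC[C@@H](OC(=O)/C=C/c2ccc(O[Si](C(C)C)(C(C)C)C(C)C)cc2)[C@](C)(/C=C/OC/C=C\CO[Si](C)(C)C)C1=O | intermediate (not isolated)
16 | (1R,2S)-2-[(E)-2-{[(Z)-4-hydroxybut-2-en-1-yl]oxy}ethenyl]-2,4,4-trimethyl-3-oxocyclohexyl (E)-4-(triisopropylsilyloxy)cinnamate | CC1(C)CC[C@@H](OC(=O)/C=C/c2ccc(O[Si](C(C)C)(C(C)C)C(C)C)cc2)[C@](C)(/C=C/OC/C=C\CO)C1=O | intermediate
17 | (1R,2S)-2,4,4-trimethyl-3-oxo-2-[(E)-2-{[(Z)-4-oxobut-2-en-1-yl]oxy}ethenyl]cyclohexyl (E)-4-(triisopropylsilyloxy)cinnamate | CC1(C)CC[C@@H](OC(=O)/C=C/c2ccc(O[Si](C(C)C)(C(C)C)C(C)C)cc2)[C@](C)(/C=C/OC/C=C\C=O)C1=O | intermediate (not isolated)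
18 | (1R,2S)-2,4,4-trimethyl-3-oxo-2-[(E)-2-{[(E)-4-oxobut-2-en-1-yl]oxy}ethenyl]cyclohexyl (E)-4-(triisopropylsilyloxy)cinnamate | CC1(C)CC[C@@H](OC(=O)/C=C/c2ccc(O[Si](C(C)C)(C(C)C)C(C)C)cc2)[C@](C)(/C=C/OC/C=C/C=O)C1=O | intermediate
19 | (1R,2S)-2-(3-ethenyl-1,4-dioxobutan-2-yl)-2,4,4-trimethyl-3-oxocyclohexyl (E)-4-(triisopropylsilyloxy)cinnamate (C9 as in the target, C8 epimers) | CC1(C)CC[C@@H](OC(=O)/C=C/c2ccc(O[Si](C(C)C)(C(C)C)C(C)C)cc2)[C@](C)([C@@H](C=O)C(C=O)C=C)C1=O | intermediate (not isolated)
20 | 1β-[(E)-4-(triisopropylsilyloxy)cinnamoyloxy]-5α-hydroxydrim-7-ene-11,12-dial | CC1(C)CC[C@@H](OC(=O)/C=C/c2ccc(O[Si](C(C)C)(C(C)C)C(C)C)cc2)[C@]2(C)[C@@H](C=O)C(C=O)=CC[C@@]12O | intermediate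
21 | 1β-[(E)-4-hydroxycinnamoyloxy]-5α-hydroxydrim-7-ene-11,12-dial (CNP0323926.1) | CC1(C)CC[C@@H](OC(=O)/C=C/c2ccc(O)cc2)[C@]2(C)[C@@H](C=O)C(C=O)=CC[C@@]12O | target

Total step count: 10. Longest linear sequence: 9 steps (steps 1, 2 and 4 to 10, from 1 to 21); step 3 is a one-step side branch.

Steps most likely to fail

1. Step 9 (key step). The base stage may lose kinetic control: the vinylogous aldol at the crowded C5 ketone may revert or close through the folded rotamer to the cis-fused ring fusion, and contact with DBU may epimerise C9. The fallback sets out from 19, isolated after the thermal stage alone. TBSOTf and Et3N in CH2Cl2 at −78 °C would convert both formyl groups into silyl enol ethers and give the bis(silyl enol ether) F1, in which C12 is part of a 1-silyloxydiene. BF3·OEt2 in CH2Cl2 at −78 °C would then effect an intramolecular vinylogous Mukaiyama aldol addition of C6 to the C5 ketone, irreversible under these non-basic conditions, to give the ring-closed C11 silyl enol ether F2. HF·pyridine would finally cleave the enol and aryl silyl ethers, the C11 enol being protonated at C9 from the α face, anti to the axial C10 methyl group. The sequence comes back to the route at 21.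

2. Step 2. Formation of the tetrasubstituted enolate next to the lithium alkoxide may be incomplete, with O-allylation or retro-aldol opening of the aldolate competing and the anti selectivity eroding. The fallback sets out from 1. Copper-catalysed enantioselective conjugate silylation with PhMe2Si–Bpin (CuCl, NaOC(CH3)3, chiral N-heterocyclic carbene ligand) would give the β-silyl ketone F3. Its lithium enolate, which cannot undergo β-elimination, would be allylated with allyl bromide anti to the silyl group to give the allyl silyl ketone F4. Fleming–Tamao oxidation (HBF4·OEt2, then H2O2, KF, KHCO3) would convert C–Si into C–OH with retention. The sequence comes back to the route at 5.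

3. Step 7. The ring opening may be reversed by re-closure of the hydroxy enol ether to the dioxepin under trace acid, the oxocarbenium ion may lose its allyl group, and the enol ether may form as an E/Z mixture. The fallback sets out from 14, which would be heated in xylene at 150 °C with a catalytic amount of pivalic acid. Acetal cracking to the hydroxy enol ether and Claisen rearrangement in the same flask, followed by addition of the C12 hydroxyl to the new C11 aldehyde, would give the lactol F5. NaBH4 would reduce the lactol to the diol F6 without touching the hindered ketone, and a double Swern oxidation would give the dialdehyde. The sequence comes back to the route at 19, which is treated with DBU as in step 9.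

Further compounds
F1 | step 9 | (1R,2S)-2-[1,4-bis(tert-butyldimethylsilyloxy)-3-ethenylbuta-1,3-dien-2-yl]-2,4,4-trimethyl-3-oxocyclohexyl (E)-4-(triisopropylsilyloxy)cinnamate | CC1(C)CC[C@@H](OC(=O)/C=C/c2ccc(O[Si](C(C)C)(C(C)C)C(C)C)cc2)[C@](C)(C(=CO[Si](C)(C)C(C)(C)C)C(C=C)=CO[Si](C)(C)C(C)(C)C)C1=O
F2 | step 9 | C11 tert-butyldimethylsilyl enol ether of 20 (C9=C11 enol ether, C12 formyl, 5α-OH) | CC1(C)CC[C@@H](OC(=O)/C=C/c2ccc(O[Si](C(C)C)(C(C)C)C(C)C)cc2)[C@]2(C)C(=CO[Si](C)(C)C(C)(C)C)C(C=O)=CC[C@@]12O
F3 | step 2 | (3R)-3-[dimethyl(phenyl)silyl]-2,6,6-trimethylcyclohexan-1-one (C2 epimers) | CC1(C)CC[C@@H]([Si](C)(C)c2ccccc2)C(C)C1=O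
F4 | step 2 | (2R,3R)-3-[dimethyl(phenyl)silyl]-2,6,6-trimethyl-2-(prop-2-en-1-yl)cyclohexan-1-one | CC1(C)CC[C@@H]([Si](C)(C)c2ccccc2)[C@](C)(CC=C)C1=O
F5 | step 7 | (1R,2S)-2-(4-ethenyl-2-hydroxyoxolan-3-yl)-2,4,4-trimethyl-3-oxocyclohexyl (E)-4-(triisopropylsilyloxy)cinnamate (lactol epimers) | CC1(C)CC[C@@H](OC(=O)/C=C/c2ccc(O[Si](C(C)C)(C(C)C)C(C)C)cc2)[C@](C)([C@H]2C(O)OCC2C=C)C1=O
F6 | step 7 | (1R,2S)-2-[1,4-dihydroxy-3-ethenylbutan-2-yl]-2,4,4-trimethyl-3-oxocyclohexyl (E)-4-(triisopropylsilyloxy)cinnamate | CC1(C)CC[C@@H](OC(=O)/C=C/c2ccc(O[Si](C(C)C)(C(C)C)C(C)C)cc2)[C@](C)([C@@H](CO)C(CO)C=C)C1=O
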